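**Plan**

- Enabling feature: rings A and B are trans-fused, C10 is quaternary and its neighbour C9 carries C11. C9=C10 can therefore act as an (E)-3-methyl-enoyl dienophile, C5=C6–C7=C8 (C17 on C8) as the diene and C1–C4 as a four-atom tether: a 1,7,9-decatriene with C4 as a malonate carbon.
- Retrosynthesis, late cuts: remove the acetate; cut C12–C13 (B-alkyl Suzuki–Miyaura coupling) and C11=C12 (methylenation of a C8=C9 enal); return the C18 methyl to the equatorial ester of a C4 gem-diester and the C8=C9 alkene to a saturated C11 aldehyde.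
- Retrosynthesis, core cuts: cut C5–C10 and C8–C9 together (intramolecular Diels–Alder) to an acyclic trienyl imide; cut C3–C4 to a pentenylidene malonate and a 6-iodo-3-methylhex-2-enoyl oxazolidinone.
- Forward: the chain is joined at C3–C4, rings A and B close in one cycloaddition, C6=C7 is hydrogenated, C8=C9 is made by selenoxide elimination, C12 is added by methylenation, the equatorial ester becomes methyl, and C13–C16 are attached last.
- Stereochemistry: C10 and C5 come from the (S)-4-benzyloxazolidinone chelate (diene anti to benzyl, carbonyl endo, tether anti). C4 comes from hydride attack on the less hindered equatorial ester. The E dienophile comes from syn-carboalumination and E-C13=C14 from an (E)-enol triflate.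

Key step: step 7

Remark: positions are given in labdane numbering (C4 bears the ester, C10 the angular methyl, C8=C9 is the ring alkene, C11–C16 the side chain); β is the face of the C10 methyl group, α the opposite face.

**Route**

Step 1
Reactants: 1 5-chloropent-1-yne
Product: 3 ethyl (E)-6-chloro-3-methylhex-2-enoate, via alkenyldimethylalane 2 (not isolated)
Conditions: Me3Al, Cp2ZrCl2 (cat.), CH2Cl2, 0 °C to rt; then ClCO2Et, 0 °C to rt
Reagents that add atoms: trimethylaluminium, C[Al](C)C; ethyl chloroformate, CCOC(=O)Cl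
Why: Zirconium-catalysed syn-methylalumination of the terminal alkyne (Negishi carboalumination) places aluminium on C1 and methyl on C2 on the same side, and the alkenylalane is acylated by the chloroformate with retention, so the enoate should form as the E isomer while the primary chloride is inert to Me3Al.

Step 2
Reactants: 3 ethyl (E)-6-chloro-3-methylhex-2-enoate
Product: 4 (E)-6-chloro-3-methylhex-2-enoic acid
Conditions: LiOH, THF/H2O, rt; then 1 M HCl
Reagents that add atoms: lithium hydroxide, [Li+].[OH-]
Why: Ester saponification is faster than substitution of the primary chloride, and the E geometry keeps the carboxylate away from C6, so the chloro acid should form without lactonisation.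

Step 3
Reactants: 4 (E)-6-chloro-3-methylhex-2-enoic acid; 5 (S)-4-benzyloxazolidin-2-one
Product: 8 (S)-4-benzyl-3-[(E)-6-chloro-3-methylhex-2-enoyl]oxazolidin-2-one, via mixed pivalic anhydride 6 (not isolated), via N-lithio oxazolidinone 7 (not isolated)
Conditions: 4, t-BuCOCl, Et3N, THF, −78 to 0 °C; 5, n-BuLi, THF, −78 °C; combine, −78 to 0 °C
Reagents that add atoms: none
Why: N-Acylation of the lithiated oxazolidinone by the pivalic mixed anhydride occurs at the less hindered enoyl carbonyl at low temperature, where the trisubstituted E alkene should neither deconjugate nor isomerise.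

Step 4
Reactants: 8 (S)-4-benzyl-3-[(E)-6-chloro-3-methylhex-2-enoyl]oxazolidin-2-one
Product: 9 (S)-4-benzyl-3-[(E)-6-iodo-3-methylhex-2-enoyl]oxazolidin-2-one
Conditions: NaI, acetone, reflux
Reagents that add atoms: sodium iodide, [Na+].[I-]
Why: Finkelstein exchange, driven by precipitation of NaCl from acetone, gives the iodide needed for alkylation of a hindered carbanion, and the imide is inert to iodide.

Step 5
Reactants: 10 dimethyl malonate; 11 (E)-pent-2-enal
Product: 12 dimethyl 2-[(E)-pent-2-en-1-ylidene]malonate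
Conditions: TiCl4, pyridine, THF, 0 °C to rt
Reagents that add atoms: none
Why: Knoevenagel condensation under TiCl4/pyridine activates the aldehyde carbonyl for 1,2-attack by the titanium enolate of the malonate, which should suppress conjugate addition and keep the E alkene of the enal.

Step 6
Reactants: 12 dimethyl 2-[(E)-pent-2-en-1-ylidene]malonate; 9 (S)-4-benzyl-3-[(E)-6-iodo-3-methylhex-2-enoyl]oxazolidin-2-one
Product: 14 dimethyl 2-{(E)-6-[(S)-4-benzyl-2-oxooxazolidin-3-yl]-4-methyl-6-oxohex-4-en-1-yl}-2-[(1E,3E)-penta-1,3-dien-1-yl]malonate, via sodium dienylmalonate 13 (not isolated)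
Conditions: 12, NaN(SiMe3)2 (1.0 equiv), THF, −78 °C; then 9, DMF, −78 °C to rt
Reagents that add atoms: none
Why: Deconjugative α-alkylation of an alkylidene malonate: deprotonation at the ε-CH2 gives an extended pentadienyl-type anion that attacks the primary iodide by SN2 at the malonate carbon, which moves both double bonds into the (1E,3E)-diene, while one equivalent of base and the soft anion leave the imide untouched.

Step 7
Reactants: 14 dimethyl 2-{(E)-6-[(S)-4-benzyl-2-oxooxazolidin-3-yl]-4-methyl-6-oxohex-4-en-1-yl}-2-[(1E,3E)-penta-1,3-dien-1-yl]malonate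
Product: 15 dimethyl (4aS,5S,6S,8aR)-5-{[(S)-4-benzyl-2-oxooxazolidin-3-yl]carbonyl}-4a,6-dimethyl-3,4,4a,5,6,8a-hexahydronaphthalene-1,1(2H)-dicarboxylate (trans-fused; 10β-methyl, 5α-H, 8β-methyl, 9β-acyl, C6=C7)
Conditions: Me2AlCl (3 equiv), CH2Cl2, −30 to 0 °C
Reagents that add atoms: none
Why: Two equivalents of Me2AlCl turn the imide into a cationic aluminium chelate of its two carbonyl groups, which holds the enoyl unit s-cis and lowers its LUMO, and the tethered diene then adds suprafacially across C9=C10 in a concerted, asynchronous [4+2] cycloaddition; the closest known reaction type is the Lewis acid-promoted intramolecular Diels–Alder reaction of 2,8,10-trienoyl oxazolidinone imides, here in its more demanding β,β-disubstituted form. Ring B closes as the cyclohexene of the cycloaddition (bonds C5–C10 and C8–C9) and ring A closes at the same time as the six-membered ring spanned by the C1–C4 tether, a closure favoured by the geminal esters at C4. C10 is set by the auxiliary, because the benzyl group covers one face of the chelated dienophile and the diene adds to the opposite (Cα-si) face, and C5 follows from C10 through the transition state with the carbonyl endo and the tether anti, which gives the trans ring fusion. C9 follows from the E geometry of the dienophile (acyl cis to the C10 methyl) and C8 from the E geometry of the diene terminus combined with endo addition. The step needs endo over exo addition and one π-face over the other: the first is secured by the Lewis acid-bound carbonyl and the chair-like tether, the second by the (S)-benzyl group on the rigid chelate.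

Step 8
Reactants: 15 cycloadduct (C6=C7)
Product: 16 dimethyl (4aS,5S,6S,8aR)-5-{[(S)-4-benzyl-2-oxooxazolidin-3-yl]carbonyl}-4a,6-dimethyloctahydronaphthalene-1,1(2H)-dicarboxylate
Conditions: H2 (1 atm), 10% Pd on carbon, EtOAc, rt
Reagents that add atoms: none
Why: Heterogeneous hydrogenation saturates the only alkene, the disubstituted C6=C7, and neither the imide, the esters nor the C-benzyl group is reduced under these conditions.

Step 9
Reactants: 16 saturated imide
Product: 17 dimethyl (4aS,5S,6S,8aR)-5-[(ethylsulfanyl)carbonyl]-4a,6-dimethyloctahydronaphthalene-1,1(2H)-dicarboxylate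
Conditions: EtSH, n-BuLi, THF, 0 °C to rt; aqueous work-up
Reagents that add atoms: ethanethiol, CCS
Why: Thiolate cleavage of an N-acyl oxazolidinone: the small, soft lithium thiolate attacks the exocyclic carbonyl even when it is hindered and releases the auxiliary for recovery, while the two neopentyl methyl esters should not react at this temperature.

Step 10
Reactants: 17 thioester
Product: 18 dimethyl (4aS,5S,6S,8aR)-5-formyl-4a,6-dimethyloctahydronaphthalene-1,1(2H)-dicarboxylate
Conditions: Et3SiH, 10% Pd on carbon, acetone, rt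
Reagents that add atoms: none
Why: Fukuyama reduction: palladium inserts into the C–S bond and the silane delivers hydride, so the reduction should stop at the aldehyde and leave the methyl esters alone.

Step 11
Reactants: 18 saturated C11 aldehyde
Product: 22 dimethyl (4aS,8aR)-5-formyl-4a,6-dimethyl-3,4,4a,7,8,8a-hexahydronaphthalene-1,1(2H)-dicarboxylate, via silyl enol ether 19 (not isolated), via selanyl aldehyde 20 (not isolated), via selenoxide 21 (not isolated)
Conditions: Me3SiOTf, Et3N, CH2Cl2, 0 °C; PhSeCl, −78 °C; then 30% H2O2, pyridine, 0 °C to rt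
Reagents that add atoms: none
Why: Soft enolisation gives the silyl enol ether, electrophilic selenenylation should occur at C9 from the α face, away from the axial methyl groups on C8 and C10, and the selenoxide then undergoes syn-elimination with the cis H-8, the only β-hydrogen, to give the tetrasubstituted enal and relieve the 1,3-diaxial methyl–methyl strain.

Step 12
Reactants: 22 C8=C9 enal
Product: 23 dimethyl (4aS,8aR)-5-ethenyl-4a,6-dimethyl-3,4,4a,7,8,8a-hexahydronaphthalene-1,1(2H)-dicarboxylate
Conditions: Ph3PCH3Br, KOt-Bu, THF, 0 °C to rt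
Reagents that add atoms: methyltriphenylphosphonium bromide, C[P+](c1ccccc1)(c1ccccc1)c1ccccc1.[Br-]
Why: Wittig methylenation with the unstabilised ylide is fast even for hindered β,β-disubstituted enals of this cyclocitral type and does not touch the esters.

Step 13
Reactants: 23 diene gem-diester
Product: 24 methyl (1S,4aS,8aR)-5-ethenyl-1-(hydroxymethyl)-4a,6-dimethyl-1,2,3,4,4a,7,8,8a-octahydronaphthalene-1-carboxylate (4α-CH2OH, 4β-CO2Me)
Conditions: LiAlH(Ot-Bu)3, THF, rt to 50 °C
Reagents that add atoms: none
Why: Mono-reduction of a disubstituted malonate by the bulky hydride LiAlH(Ot-Bu)3: the equatorial (α) ester should be attacked because the axial ester is shielded by the syn-axial C10 methyl group, and the alkoxyaluminate formed deactivates the remaining ester, which sets C4 with the ester β.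

Step 14
Reactants: 24 hydroxymethyl ester
Product: 25 methyl (1R,4aS,8aR)-5-ethenyl-1-(iodomethyl)-4a,6-dimethyl-1,2,3,4,4a,7,8,8a-octahydronaphthalene-1-carboxylate
Conditions: PPh3, I2, imidazole, toluene, 80 °C
Reagents that add atoms: iodine, [I][I]
Why: Appel-type iodination replaces the neopentyl hydroxyl by SN2 displacement of the alkoxyphosphonium ion, a path that needs heating but cannot rearrange because no cation is formed.

Step 15
Reactants: 25 neopentyl iodide
Product: 26 methyl (1S,4aS,8aR)-5-ethenyl-1,4a,6-trimethyl-1,2,3,4,4a,7,8,8a-octahydronaphthalene-1-carboxylate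
Conditions: Bu3SnH, AIBN (cat.), toluene, 80 °C
Reagents that add atoms: none
Why: Radical chain dehalogenation: the stannyl radical abstracts iodine and the primary C18 radical, which has no alkene within reach, takes hydrogen from Bu3SnH to give the C18 methyl group.

Step 16
Reactants: 27 methyl acetoacetate
Product: 28 methyl (E)-3-{[(trifluoromethyl)sulfonyl]oxy}but-2-enoate
Conditions: Tf2O, aq. Me4NOH, toluene, 5 °C
Reagents that add atoms: trifluoromethanesulfonic anhydride, O=S(=O)(OS(=O)(=O)C(F)(F)F)C(F)(F)F
Why: O-Triflation of the β-keto ester enolate under non-chelating conditions (tetramethylammonium counter-ion, two-phase system) is known to favour the E enol triflate, with the triflate trans to the ester.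

Step 17
Reactants: 26 vinyl diene ester; 28 methyl (E)-3-{[(trifluoromethyl)sulfonyl]oxy}but-2-enoate
Product: 30 methyl (1S,4aS,8aR)-5-[(E)-5-methoxy-3-methyl-5-oxopent-3-en-1-yl]-1,4a,6-trimethyl-1,2,3,4,4a,7,8,8a-octahydronaphthalene-1-carboxylate, via B-alkyl borane 29 (not isolated)
Conditions: 26, 9-BBN, THF, 0 °C to rt; then 28, PdCl2(dppf) (cat.), aq. K3PO4, DMF, 50 °C
Reagents that add atoms: none
Why: 9-BBN should hydroborate only the monosubstituted vinyl group with boron at the terminal carbon (the tetrasubstituted alkene is inert), and B-alkyl Suzuki–Miyaura coupling with the enol triflate proceeds with retention at the sp2 carbon, so C12–C13 forms with C12 trans to C15.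

Step 18
Reactants: 30 C15,C19 diester
Product: 31 methyl (1S,4aS,8aR)-5-[(E)-5-hydroxy-3-methylpent-3-en-1-yl]-1,4a,6-trimethyl-1,2,3,4,4a,7,8,8a-octahydronaphthalene-1-carboxylate
Conditions: i-Bu2AlH (2.2 equiv), CH2Cl2, −78 °C
Reagents that add atoms: none
Why: At −78 °C i-Bu2AlH reduces the unhindered conjugated ester by 1,2-addition to the allylic alcohol, whereas the axial neopentyl ester on C4, flanked by the C10 methyl group, should react far more slowly.

Step 19
Reactants: 31 C15 allylic alcohol
Product: 32 methyl (1S,4aS,8aR)-5-[(E)-5-acetoxy-3-methylpent-3-en-1-yl]-1,4a,6-trimethyl-1,2,3,4,4a,7,8,8a-octahydronaphthalene-1-carboxylate (target, CNP0206695.1)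
Conditions: Ac2O, pyridine, DMAP (cat.), CH2Cl2, rt
Reagents that add atoms: acetic anhydride, CC(=O)OC(C)=O
Why: DMAP-catalysed acylation of the primary allylic alcohol with acetic anhydride gives the acetate without affecting the hindered methyl ester.

**Compound list**

1 | 5-chloropent-1-yne | C#CCCCCl | starting material
2 | (E)-(5-chloro-2-methylpent-1-en-1-yl)dimethylalane | C[Al](C)/C=C(\C)CCCCl | intermediate
3 | ethyl (E)-6-chloro-3-methylhex-2-enoate | CCOC(=O)/C=C(\C)CCCCl | intermediate
4 | (E)-6-chloro-3-methylhex-2-enoic acid | OC(=O)/C=C(\C)CCCCl | intermediate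
5 | (S)-4-benzyloxazolidin-2-one | O=C1OC[C@H](Cc2ccccc2)N1 | starting material
6 | (E)-6-chloro-3-methylhex-2-enoic pivalic anhydride | CC(C)(C)C(=O)OC(=O)/C=C(\C)CCCCl | intermediate
7 | lithium (S)-4-benzyl-2-oxooxazolidin-3-ide | [Li+].O=C1OC[C@H](Cc2ccccc2)[N-]1 | intermediate
8 | (S)-4-benzyl-3-[(E)-6-chloro-3-methylhex-2-enoyl]oxazolidin-2-one | ClCCC/C(C)=C/C(=O)N1C(=O)OC[C@@H]1Cc1ccccc1 | intermediate
9 | (S)-4-benzyl-3-[(E)-6-iodo-3-methylhex-2-enoyl]oxazolidin-2-one | ICCC/C(C)=C/C(=O)N1C(=O)OC[C@@H]1Cc1ccccc1 | intermediate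
10 | dimethyl malonate | COC(=O)CC(=O)OC | starting material
11 | (E)-pent-2-enal | CC/C=C/C=O | starting material
12 | dimethyl 2-[(E)-pent-2-en-1-ylidene]malonate | CC/C=C/C=C(C(=O)OC)C(=O)OC | intermediate
13 | sodium (2E,4E)-1,1-bis(methoxycarbonyl)hexa-2,4-dien-1-ide | [Na+].C/C=C/C=C/[C-](C(=O)OC)C(=O)OC | intermediate
14 | dimethyl 2-{(E)-6-[(S)-4-benzyl-2-oxooxazolidin-3-yl]-4-methyl-6-oxohex-4-en-1-yl}-2-[(1E,3E)-penta-1,3-dien-1-yl]malonate | C/C=C/C=C/C(C(=O)OC)(C(=O)OC)CCC/C(C)=C/C(=O)N1C(=O)OC[C@@H]1Cc1ccccc1 | intermediate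
15 | dimethyl (4aS,5S,6S,8aR)-5-{[(S)-4-benzyl-2-oxooxazolidin-3-yl]carbonyl}-4a,6-dimethyl-3,4,4a,5,6,8a-hexahydronaphthalene-1,1(2H)-dicarboxylate | COC(=O)C1(C(=O)OC)CCC[C@]2(C)[C@@H](C(=O)N3C(=O)OC[C@@H]3Cc3ccccc3)[C@@H](C)C=C[C@@H]12 | intermediate
16 | dimethyl (4aS,5S,6S,8aR)-5-{[(S)-4-benzyl-2-oxooxazolidin-3-yl]carbonyl}-4a,6-dimethyloctahydronaphthalene-1,1(2H)-dicarboxylate | COC(=O)C1(C(=O)OC)CCC[C@]2(C)[C@@H](C(=O)N3C(=O)OC[C@@H]3Cc3ccccc3)[C@@H](C)CC[C@@H]12 | intermediate
17 | dimethyl (4aS,5S,6S,8aR)-5-[(ethylsulfanyl)carbonyl]-4a,6-dimethyloctahydronaphthalene-1,1(2H)-dicarboxylate | COC(=O)C1(C(=O)OC)CCC[C@]2(C)[C@@H](C(=O)SCC)[C@@H](C)CC[C@@H]12 | intermediate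
18 | dimethyl (4aS,5S,6S,8aR)-5-formyl-4a,6-dimethyloctahydronaphthalene-1,1(2H)-dicarboxylate | COC(=O)C1(C(=O)OC)CCC[C@]2(C)[C@@H](C=O)[C@@H](C)CC[C@@H]12 | intermediate
19 | dimethyl (4aS,6S,8aR)-4a,6-dimethyl-5-[(trimethylsilyloxy)methylidene]octahydronaphthalene-1,1(2H)-dicarboxylate (enol ether geometry not defined) | COC(=O)C1(C(=O)OC)CCC[C@]2(C)C(=CO[Si](C)(C)C)[C@@H](C)CC[C@@H]12 | intermediate
20 | dimethyl (4aS,5R,6S,8aS)-5-formyl-4a,6-dimethyl-5-(phenylselanyl)octahydronaphthalene-1,1(2H)-dicarboxylate (9α-SePh) | COC(=O)C1(C(=O)OC)CCC[C@]2(C)[C@](C=O)([Se]c3ccccc3)[C@@H](C)CC[C@@H]12 | intermediate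
21 | selenoxide of 20 (9α-phenylseleninyl; selenium configuration not defined) | COC(=O)C1(C(=O)OC)CCC[C@]2(C)[C@](C=O)([Se](=O)c3ccccc3)[C@@H](C)CC[C@@H]12 | intermediate
22 | dimethyl (4aS,8aR)-5-formyl-4a,6-dimethyl-3,4,4a,7,8,8a-hexahydronaphthalene-1,1(2H)-dicarboxylate | COC(=O)C1(C(=O)OC)CCC[C@]2(C)C(C=O)=C(C)CC[C@@H]12 | intermediate
23 | dimethyl (4aS,8aR)-5-ethenyl-4a,6-dimethyl-3,4,4a,7,8,8a-hexahydronaphthalene-1,1(2H)-dicarboxylate | COC(=O)C1(C(=O)OC)CCC[C@]2(C)C(C=C)=C(C)CC[C@@H]12 | intermediate
24 | methyl (1S,4aS,8aR)-5-ethenyl-1-(hydroxymethyl)-4a,6-dimethyl-1,2,3,4,4a,7,8,8a-octahydronaphthalene-1-carboxylate | COC(=O)[C@@]1(CO)CCC[C@]2(C)C(C=C)=C(C)CC[C@@H]12 | intermediate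
25 | methyl (1R,4aS,8aR)-5-ethenyl-1-(iodomethyl)-4a,6-dimethyl-1,2,3,4,4a,7,8,8a-octahydronaphthalene-1-carboxylate | COC(=O)[C@@]1(C[I])CCC[C@]2(C)C(C=C)=C(C)CC[C@@H]12 | intermediate
26 | methyl (1S,4aS,8aR)-5-ethenyl-1,4a,6-trimethyl-1,2,3,4,4a,7,8,8a-octahydronaphthalene-1-carboxylate | COC(=O)[C@@]1(C)CCC[C@]2(C)C(C=C)=C(C)CC[C@@H]12 | intermediate
27 | methyl acetoacetate (methyl 3-oxobutanoate) | CC(=O)CC(=O)OC | starting material
28 | methyl (E)-3-{[(trifluoromethyl)sulfonyl]oxy}but-2-enoate | COC(=O)/C=C(\C)OS(=O)(=O)C(F)(F)F | intermediate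
29 | methyl (1S,4aS,8aR)-5-[2-(9-borabicyclo[3.3.1]nonan-9-yl)ethyl]-1,4a,6-trimethyl-1,2,3,4,4a,7,8,8a-octahydronaphthalene-1-carboxylate | COC(=O)[C@@]1(C)CCC[C@]2(C)C(CCB3C4CCCC3CCC4)=C(C)CC[C@@H]12 | intermediate
30 | methyl (1S,4aS,8aR)-5-[(E)-5-methoxy-3-methyl-5-oxopent-3-en-1-yl]-1,4a,6-trimethyl-1,2,3,4,4a,7,8,8a-octahydronaphthalene-1-carboxylate | COC(=O)[C@@]1(C)CCC[C@]2(C)C(CC/C(C)=C/C(=O)OC)=C(C)CC[C@@H]12 | intermediate
31 | methyl (1S,4aS,8aR)-5-[(E)-5-hydroxy-3-methylpent-3-en-1-yl]-1,4a,6-trimethyl-1,2,3,4,4a,7,8,8a-octahydronaphthalene-1-carboxylate | COC(=O)[C@@]1(C)CCC[C@]2(C)C(CC/C(C)=C/CO)=C(C)CC[C@@H]12 | intermediate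
32 | methyl (1S,4aS,8aR)-5-[(E)-5-acetoxy-3-methylpent-3-en-1-yl]-1,4a,6-trimethyl-1,2,3,4,4a,7,8,8a-octahydronaphthalene-1-carboxylate (methyl 15-acetoxylabda-8,13E-dien-19-oate) | COC(=O)[C@@]1(C)CCC[C@]2(C)C(CC/C(C)=C/COC(C)=O)=C(C)CC[C@@H]12 | target

**Step count and risks**

Total step count: 19. Longest linear sequence: 17 steps (steps 1–4, 6–15, 17–19); steps 5 and 16 make the two side fragments.

Steps most likely to fail:

Step 7. The β,β-disubstituted dienophile may add too slowly, so that Lewis acid-induced isomerisation or oligomerisation of the diene competes, or the endo and facial preferences may erode at the temperature needed. The fallback moves stereocontrol from the auxiliary to a catalyst. It sets out from acid 4: acyl transfer from its mixed anhydride 6 to oxazolidin-2-one (Et3N, LiCl) would give 3-[(E)-6-chloro-3-methylhex-2-enoyl]oxazolidin-2-one F1, NaI exchange would give 3-[(E)-6-iodo-3-methylhex-2-enoyl]oxazolidin-2-one F2, and alkylation of the sodium salt 13 would give the achiral trienyl imide F3. F3 would be cyclised with the bis(oxazoline) complex of divalent copper [Cu((R,R)-t-Bu-box)](SbF6)2 (catalytic, CH2Cl2, rt). This is a known catalysed intramolecular Diels–Alder reaction of trienyl imides, and the square-planar chelate of the (R,R) ligand should expose the same Cα-si face; a higher loading may be needed if the malonate competes for the metal. The cycloadduct F4 would be hydrogenated to the dihydro adduct F5 and cleaved with LiSEt, which comes back to the route at thioester 17.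

Step 11. Selenenylation must build a fully substituted C9 next to the quaternary C10; the enol ether may form slowly, the selenium electrophile may not reach C9, and the elimination depends on selenium entering cis to H-8. The fallback replaces the two-electron selenium sequence by a single-electron desaturation that needs no bond to C9 and no syn relationship: aldehyde 18 would be heated with 2-iodoxybenzoic acid (IBX) in DMSO at 70 °C. It sets out from 18 and comes back at enal 22 without a new compound.

Step 13. Discrimination between the two esters may be incomplete, through attack on the axial ester or over-reduction to the diol. The fallback differentiates the esters by hydrolysis rate instead of hydride attack. It sets out from diester 23: partial saponification (KOH, aq. MeOH) of the more exposed equatorial ester would give the half acid F6, oxalyl chloride (cat. DMF, CH2Cl2) would give the acid chloride F7, and NaBH4 in THF at 0 °C would reduce only the acid chloride, which comes back to the route at hydroxy ester 24.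

**Further compounds**

F1 | step 7 | 3-[(E)-6-chloro-3-methylhex-2-enoyl]oxazolidin-2-one | ClCCC/C(C)=C/C(=O)N1CCOC1=O
F2 | step 7 | 3-[(E)-6-iodo-3-methylhex-2-enoyl]oxazolidin-2-one | ICCC/C(C)=C/C(=O)N1CCOC1=O
F3 | step 7 | dimethyl 2-[(E)-4-methyl-6-oxo-6-(2-oxooxazolidin-3-yl)hex-4-en-1-yl]-2-[(1E,3E)-penta-1,3-dien-1-yl]malonate | C/C=C/C=C/C(C(=O)OC)(C(=O)OC)CCC/C(C)=C/C(=O)N1CCOC1=O
F4 | step 7 | dimethyl (4aS,5S,6S,8aR)-4a,6-dimethyl-5-[(2-oxooxazolidin-3-yl)carbonyl]-3,4,4a,5,6,8a-hexahydronaphthalene-1,1(2H)-dicarboxylate | COC(=O)C1(C(=O)OC)CCC[C@]2(C)[C@@H](C(=O)N3CCOC3=O)[C@@H](C)C=C[C@@H]12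
F5 | step 7 | dimethyl (4aS,5S,6S,8aR)-4a,6-dimethyl-5-[(2-oxooxazolidin-3-yl)carbonyl]octahydronaphthalene-1,1(2H)-dicarboxylate | COC(=O)C1(C(=O)OC)CCC[C@]2(C)[C@@H](C(=O)N3CCOC3=O)[C@@H](C)CC[C@@H]12
F0 | step 11 | none | none
F6 | step 13 | (1S,4aS,8aR)-5-ethenyl-1-(methoxycarbonyl)-4a,6-dimethyl-1,2,3,4,4a,7,8,8a-octahydronaphthalene-1-carboxylic acid | COC(=O)[C@@]1(C(=O)O)CCC[C@]2(C)C(C=C)=C(C)CC[C@@H]12
F7 | step 13 | methyl (1R,4aS,8aR)-1-(chlorocarbonyl)-5-ethenyl-4a,6-dimethyl-1,2,3,4,4a,7,8,8a-octahydronaphthalene-1-carboxylate | COC(=O)[C@@]1(C(Cl)=O)CCC[C@]2(C)C(C=C)=C(C)CC[C@@H]12
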